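You have 0.10 M of electrophile, the limiting reagent, against 0.200 M of nucleophile fed over 8.0 h, and the buffer base in this flask is cut to 0.300 M, below both earlier runs. The decision is whether this recipe can stand to 15 h or needs more nucleophile.

all flasks: electrophile 0.10 M

| run | nucleophile | buffer base | buffer acid | remark | time |
|---|---|---|---|---|---|
| noon | 0.20 M (fed, over 8.0 h) | 0.42 M | 0.010 M | run made earlier |  |
| summer | 0.20 M (fed, over 8.0 h) | 0.66 M | 0.010 M | run made earlier |  |
| flask | 0.200 M (fed, over 8.0 h) | 0.300 M | 0.0100 M |  | 15 h |

- noon (time / h: electrophile / %, target / %): 1.00: 98.0, 1.2; 3.00: 84.6, 14.6; 6.00: 54.6, 42.2; 10.0: 23.1, 63.2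
- summer (time / h: electrophile / %, target / %): 2.50: 89.1, 10.1; 5.00: 64.6, 33.7; 6.00: 54.4, 42.1; 10.0: 22.6, 63.3

(standard deviation of a reading: 0.5 percentage points)

* part of the electrophile that has reacted at 15 h
* pH of the solution at 15 h

- the numbers in the tables scatter by 0.5 percentage points (one standard deviation)
- the earlier runs do not show the pH; that part of a forecast is a guess

At 10.0 h the noon and summer runs hold 23.1% and 22.6% of electrophile, no further apart than the scatter of 0.5 percentage points, so I take the base out of the rate and reckon the flask as the noon run.

Work in fractions of the charge. Exposure is the hours of whole nucleophile charge the electrophile has met. Once the feed is over, its share is time minus half the dosing time, 6.00 h by 10.0 h. The correction is what reaction eats: the ratio of charges, 0.500, times the area under the spent fraction of electrophile, which the noon readings put at 3.54 h. Exposure is then 4.23 h. The negative logarithm of the fraction left, over exposure, reads 0.346 h⁻¹, the rate per whole charge.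

For the flask at 15 h, letting the spent fraction climb to whole, the area grows to 7.96 h and exposure to 7.02 h. So I expect 8.79% of the electrophile left, 91.2% reacted. If each electrophile frees one acid, that costs about a third of the base charge at most, so I keep the recipe. The pH is not in the runs.

The forecast gives 88% and pH 7.5, holding of the earlier runs that “the buffer was never limiting”; its conversion is lower than mine.

The flask gives 91.8% and pH 9.51, so the forecast's conversion stands within tolerance while its pH is low.

    protonated nucleophile ⇌ nucleophile + acid, settled at all times (K = 3.20 × 10⁻⁴ M)
    electrophile + nucleophile → acid + target + leaving group (k = 4.92 × 10⁻⁴ L mol⁻¹ s⁻¹)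
    buffer acid ⇌ buffer base + acid, settled at all times (K = 6.30 × 10⁻¹⁰ M)
    target + leaving group → side product (k = 2.63 × 10⁻⁴ L mol⁻¹ s⁻¹)

At 15.0 h the flask keeps 8.2% of its electrophile against the reckoned 8.79%. A neighbour flask with 0.040 M of electrophile has 5.00 equiv of nucleophile, so its ratio of charges falls to 0.200 while the fed exposure stays 11.0 h. Keeping the area reckoned above, exposure is 9.41 h, and 0.346 h⁻¹ leaves 3.85%. That neighbour flask holds 3.7% of its electrophile.

(The runs stem from a simulated flask with made-up constants, noise included.)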